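**Retrosynthetic overview**
1. Target 26 ⇐ quinone 25 (dithionite reduction) ⇐ trimethyl ether seco acid 24 (oxidative demethylation). The isopropenyl/propanoic acid pair comes from acid-induced opening of the ring A ε-lactone 23.
2. Lactone 23 ⇐ trans-fused 4,4-dimethyl-3-ketone 21 (Baeyer–Villiger, then benzylic C7 oxidation) ⇐ enone 19 (reductive methylation) ⇐ 1,5-diketone 18 (intramolecular aldol).
3. Key C–C bond (C10–C1, quaternary stereocentre): intermolecular Michael addition of the chiral enamine 15 of 1-methyl-2-tetralone 13 to ethyl vinyl ketone 16.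
4. Tetralone 13 ⇐ 1-tetralone 9 (methyl addition, dehydration, epoxide rearrangement) ⇐ arene 5 (succinoylation, reduction, cyclisation) ⇐ 1,2,4-trimethoxybenzene 1 + acetone 2 (directed ortho-lithiation).
5. Ring order: ring C is bought, ring B is closed by Friedel–Crafts acylation, ring A is made by Robinson annulation and then cleaved again.

Convention (one line): positions are cited with abietane numbering (C10 = quaternary benzylic carbon, C5 = its CH neighbour, C7 = benzylic carbon of ring B, C11/C12/C13/C14 = ring C carbons bearing O, OMe, isopropyl, O, and C1–C4 = ring A or its seco chain).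

**Route**

Step 1
Reactants: 1 1,2,4-trimethoxybenzene; 2 acetone
Product: 4 2-(2,3,6-trimethoxyphenyl)propan-2-ol, via 2,3,6-trimethoxyphenyllithium 3 (not isolated)
Conditions: n-BuLi (1.1 equiv), THF, 0 °C to rt, 2 h; then acetone, −78 °C to rt; H2O
Reagents that add atoms: none
Why: Directed ortho-metalation removes the one ring proton flanked by two methoxy groups, and the aryllithium then undergoes 1,2-addition to acetone.

Step 2
Reactants: 4 2-(2,3,6-trimethoxyphenyl)propan-2-ol
Product: 5 1,2,4-trimethoxy-3-(propan-2-yl)benzene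
Conditions: Et3SiH (2 equiv), CF3CO2H (5 equiv), CH2Cl2, 0 °C to rt
Reagents that add atoms: none
Why: Ionic hydrogenation works because the tertiary benzylic alcohol ionises readily in CF3CO2H and the cation is trapped by hydride from the silane.

Step 3
Reactants: 5 1,2,4-trimethoxy-3-(propan-2-yl)benzene; 6 succinic anhydride
Product: 7 4-oxo-4-[2,4,5-trimethoxy-3-(propan-2-yl)phenyl]butanoic acid
Conditions: AlCl3 (2.3 equiv), CH2Cl2/MeNO2, 0 °C, 3 h; then ice/aq. HCl
Reagents that add atoms: none
Why: Friedel–Crafts acylation (Haworth succinoylation) goes to the free position that is ortho to one methoxy group and para to another (future C8), which is far more activated than the position that is ortho to methoxy and para to isopropyl, and the low temperature avoids ether cleavage.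

Step 4
Reactants: 7 4-oxo-4-[2,4,5-trimethoxy-3-(propan-2-yl)phenyl]butanoic acid
Product: 8 4-[2,4,5-trimethoxy-3-(propan-2-yl)phenyl]butanoic acid
Conditions: Et3SiH (3 equiv), CF3CO2H, 55 °C, 12 h
Reagents that add atoms: none
Why: Ionic hydrogenation takes an electron-rich aryl ketone down to the methylene through the stabilised benzylic cation and leaves the carboxylic acid and the ethers alone.

Step 5
Reactants: 8 4-[2,4,5-trimethoxy-3-(propan-2-yl)phenyl]butanoic acid
Product: 9 5,7,8-trimethoxy-6-(propan-2-yl)-3,4-dihydronaphthalen-1(2H)-one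
Conditions: P2O5/MeSO3H (1:10 w/w), rt, 3 h
Reagents that add atoms: none
Why: Intramolecular Friedel–Crafts acylation closes the six-membered ring B at the only free ring position (future C9), which is activated by an ortho methoxy group.

Step 6
Reactants: 9 5,7,8-trimethoxy-6-(propan-2-yl)-3,4-dihydronaphthalen-1(2H)-one
Product: 11 5,6,8-trimethoxy-4-methyl-7-(propan-2-yl)-1,2-dihydronaphthalene, via tertiary benzylic alcohol 10 (not isolated)
Conditions: MeMgBr (1.5 equiv), THF, 0 °C to rt; then crude with TsOH·H2O (cat.), toluene, 60 °C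
Reagents that add atoms: methylmagnesium bromide, C[Mg]Br
Why: Grignard 1,2-addition (helped by chelation to the peri methoxy group) gives a tertiary benzylic alcohol that loses water by acid-catalysed E1 dehydration to the conjugated endocyclic alkene.

Step 7
Reactants: 11 5,6,8-trimethoxy-4-methyl-7-(propan-2-yl)-1,2-dihydronaphthalene
Product: 13 rac-5,7,8-trimethoxy-1-methyl-6-(propan-2-yl)-3,4-dihydronaphthalen-2(1H)-one, via epoxide 12 (not isolated)
Conditions: mCPBA (1.1 equiv), CH2Cl2, 0 °C; then crude with TsOH·H2O (cat.), toluene, 80 °C; used at once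
Reagents that add atoms: mCPBA (3-chloroperoxybenzoic acid), OOC(=O)c1cccc(Cl)c1
Why: Prilezhaev epoxidation of the electron-rich styrene followed by acid-catalysed Meinwald rearrangement (opening to the tertiary benzylic cation and 1,2-hydride shift) gives the 1-methyl-2-tetralone, whose labile stereocentre is left racemic on purpose.

Step 8
Reactants: 13 rac-5,7,8-trimethoxy-1-methyl-6-(propan-2-yl)-3,4-dihydronaphthalen-2(1H)-one; 14 (R)-1-phenylethylamine
Product: 15 5,7,8-trimethoxy-1-methyl-N-[(1R)-1-phenylethyl]-6-(propan-2-yl)-3,4-dihydronaphthalen-2-amine (secondary enamine in equilibrium with its imine)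
Conditions: 14 (1.1 equiv), TsOH·H2O (cat.), toluene, reflux, Dean–Stark, 16 h; concentrated and used crude
Reagents that add atoms: none
Why: Amine–ketone condensation gives the imine/secondary enamine pair, and the enamine form erases the racemic C10 centre so that the next step can set it under auxiliary control.

Step 9
Reactants: 15 5,7,8-trimethoxy-1-methyl-N-[(1R)-1-phenylethyl]-6-(propan-2-yl)-3,4-dihydronaphthalen-2-amine; 16 ethyl vinyl ketone (pent-1-en-3-one)
Product: 18 (1R)-5,7,8-trimethoxy-1-methyl-1-(3-oxopentyl)-6-(propan-2-yl)-3,4-dihydronaphthalen-2(1H)-one, via Michael-adduct imine 17 (not isolated)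
Conditions: 16 (1.5 equiv), THF, rt to 40 °C, 4 d; then 20% aq. AcOH, rt, 2 h
Reagents that add atoms: water, O
Why: In this d'Angelo-type intermolecular Michael addition the more substituted secondary enamine adds to the enone through a compact chair-like transition state with internal N–H transfer on the face anti to the phenyl group of the (R)-auxiliary, which sets the quaternary C10 centre as (R) (β-methyl, natural series), and mild hydrolysis releases the diketone and the amine.

Step 10
Reactants: 18 (1R)-5,7,8-trimethoxy-1-methyl-1-(3-oxopentyl)-6-(propan-2-yl)-3,4-dihydronaphthalen-2(1H)-one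
Product: 19 (4aS)-5,6,8-trimethoxy-1,4a-dimethyl-7-(propan-2-yl)-4,4a,9,10-tetrahydrophenanthren-2(3H)-one
Conditions: NaOMe (1.2 equiv), MeOH, 60 °C, 4 h
Reagents that add atoms: none
Why: Intramolecular aldol condensation (second half of a Robinson annulation) closes ring A as a six-membered ring and E1cB dehydration gives the tetrasubstituted enone without touching the quaternary centre.

Step 11
Reactants: 19 (4aS)-5,6,8-trimethoxy-1,4a-dimethyl-7-(propan-2-yl)-4,4a,9,10-tetrahydrophenanthren-2(3H)-one
Product: 21 (4aS,10aR)-5,6,8-trimethoxy-1,1,4a-trimethyl-7-(propan-2-yl)-3,4,4a,9,10,10a-hexahydrophenanthren-2(1H)-one, via lithium enolate 20 (not isolated)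
Conditions: Li (2.5 equiv), NH3(l)/THF, t-BuOH (1.0 equiv), −78 °C, 30 min; isoprene; then MeI (5 equiv), −78 to −33 °C; H2O
Reagents that add atoms: methyl iodide, CI
Why: In this Stork reductive alkylation the dissolving-metal reduction protonates the β-carbon axially, anti to the angular methyl group, which sets C5–H trans to the C10 methyl (trans ring fusion), and the regiodefined lithium enolate is then C-methylated at C4.

Step 12
Reactants: 21 (4aS,10aR)-5,6,8-trimethoxy-1,1,4a-trimethyl-7-(propan-2-yl)-3,4,4a,9,10,10a-hexahydrophenanthren-2(1H)-one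
Product: 22 (5R,10S)-11,12,14-trimethoxy-4-oxa-A-homoabieta-8,11,13-trien-3-one (seven-membered lactone with the ring oxygen between the C3 carbonyl and CMe2)
Conditions: mCPBA (2.5 equiv), CHCl3, rt, dark, 3 d
Reagents that add atoms: mCPBA (3-chloroperoxybenzoic acid), OOC(=O)c1cccc(Cl)c1
Why: Baeyer–Villiger oxidation of the only ketone proceeds by migration of the quaternary C4, so oxygen is inserted between C3 and C4, and the fully substituted arene and both stereocentres are untouched.

Step 13
Reactants: 22 (5R,10S)-11,12,14-trimethoxy-4-oxa-A-homoabieta-8,11,13-trien-3-one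
Product: 23 (5R,10S)-11,12,14-trimethoxy-4-oxa-A-homoabieta-8,11,13-triene-3,7-dione
Conditions: CrO3 (3 equiv), AcOH/H2O (9:1), rt, 4 h
Reagents that add atoms: chromium trioxide, O=[Cr](=O)=O
Why: Benzylic oxidation selects the ring-fused C7 methylene, whose C–H bonds overlap with the arene π-system, over the isopropyl methine shielded by two methoxy groups, and the lactone is inert to the oxidant.

Step 14
Reactants: 23 (5R,10S)-11,12,14-trimethoxy-4-oxa-A-homoabieta-8,11,13-triene-3,7-dione
Product: 24 3-[(1S,2S)-5,7,8-trimethoxy-1-methyl-4-oxo-6-(propan-2-yl)-2-(prop-1-en-2-yl)-1,2,3,4-tetrahydronaphthalen-1-yl]propanoic acid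
Conditions: TsOH·H2O (0.3 equiv), CH2Cl2, rt, 12 h
Reagents that add atoms: none
Why: Acid-catalysed alkyl–oxygen heterolysis of the tertiary lactone followed by E1 loss of a methyl proton gives the isopropenyl group and the free acid in one eliminative ring opening that does not involve C5 or C10.

Step 15
Reactants: 24 3-[(1S,2S)-5,7,8-trimethoxy-1-methyl-4-oxo-6-(propan-2-yl)-2-(prop-1-en-2-yl)-1,2,3,4-tetrahydronaphthalen-1-yl]propanoic acid
Product: 25 3-[(1S,2S)-7-methoxy-1-methyl-4,5,8-trioxo-6-(propan-2-yl)-2-(prop-1-en-2-yl)-1,2,3,4,5,8-hexahydronaphthalen-1-yl]propanoic acid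
Conditions: (NH4)2Ce(NO3)6 (2.6 equiv), MeCN/H2O (2:1), 0 °C, 20 min
Reagents that add atoms: water, O
Why: Oxidative demethylation converts the para-related C11/C14 dimethoxy pair into the p-quinone and keeps the C12 methoxy group, while the isolated alkene and the acid survive the short cold exposure.

Step 16
Reactants: 25 3-[(1S,2S)-7-methoxy-1-methyl-4,5,8-trioxo-6-(propan-2-yl)-2-(prop-1-en-2-yl)-1,2,3,4,5,8-hexahydronaphthalen-1-yl]propanoic acid
Product: 26 3-[(1S,2S)-5,8-dihydroxy-7-methoxy-1-methyl-4-oxo-6-(propan-2-yl)-2-(prop-1-en-2-yl)-1,2,3,4-tetrahydronaphthalen-1-yl]propanoic acid (CNP0249049.1)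
Conditions: Na2S2O4 (5 equiv), EtOAc/H2O, rt, 10 min, Ar
Reagents that add atoms: none
Why: Dithionite reduction of a quinone to its hydroquinone is fast and leaves the aryl ketone, the alkene and the acid alone, and the resulting acyl hydroquinone is stabilised by hydrogen bonding to the C7 ketone.

**Compound list**
1 | 1,2,4-trimethoxybenzene | COc1ccc(OC)c(OC)c1 | starting material
2 | acetone | CC(C)=O | starting material
3 | 2,3,6-trimethoxyphenyllithium | COc1ccc(OC)c(OC)c1[Li] | intermediate
4 | 2-(2,3,6-trimethoxyphenyl)propan-2-ol | COc1ccc(OC)c(OC)c1C(C)(C)O | intermediate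
5 | 1,2,4-trimethoxy-3-(propan-2-yl)benzene | COc1ccc(OC)c(OC)c1C(C)C | intermediate
6 | succinic anhydride | O=C1CCC(=O)O1 | starting material
7 | 4-oxo-4-[2,4,5-trimethoxy-3-(propan-2-yl)phenyl]butanoic acid | COc1c(C(=O)CCC(=O)O)cc(OC)c(OC)c1C(C)C | intermediate
8 | 4-[2,4,5-trimethoxy-3-(propan-2-yl)phenyl]butanoic acid | COc1c(CCCC(=O)O)cc(OC)c(OC)c1C(C)C | intermediate
9 | 5,7,8-trimethoxy-6-(propan-2-yl)-3,4-dihydronaphthalen-1(2H)-one | COc1c(C(C)C)c(OC)c(OC)c2c1CCCC2=O | intermediate
10 | rac-5,7,8-trimethoxy-1-methyl-6-(propan-2-yl)-1,2,3,4-tetrahydronaphthalen-1-ol | COc1c(C(C)C)c(OC)c(OC)c2c1CCCC2(C)O | intermediate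
11 | 5,6,8-trimethoxy-4-methyl-7-(propan-2-yl)-1,2-dihydronaphthalene | COc1c(C(C)C)c(OC)c(OC)c2c1CCC=C2C | intermediate
12 | rac-1,2-epoxy-5,7,8-trimethoxy-1-methyl-6-(propan-2-yl)-1,2,3,4-tetrahydronaphthalene | COc1c(C(C)C)c(OC)c(OC)c2c1CCC1OC21C | intermediate
13 | rac-5,7,8-trimethoxy-1-methyl-6-(propan-2-yl)-3,4-dihydronaphthalen-2(1H)-one | COc1c(C(C)C)c(OC)c(OC)c2c1CCC(=O)C2C | intermediate
14 | (R)-1-phenylethylamine | C[C@@H](N)c1ccccc1 | starting material
15 | 5,7,8-trimethoxy-1-methyl-N-[(1R)-1-phenylethyl]-6-(propan-2-yl)-3,4-dihydronaphthalen-2-amine (enamine tautomer drawn) | CC1=C(N[C@H](C)c2ccccc2)CCc2c(OC)c(C(C)C)c(OC)c(OC)c12 | intermediate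
16 | ethyl vinyl ketone (pent-1-en-3-one) | C=CC(=O)CC | starting material
17 | N-[(1R)-1-phenylethyl]imine of (1R)-5,7,8-trimethoxy-1-methyl-1-(3-oxopentyl)-6-(propan-2-yl)-3,4-dihydronaphthalen-2(1H)-one | C[C@@H](N=C1CCc2c(OC)c(C(C)C)c(OC)c(OC)c2[C@@]1(C)CCC(=O)CC)c1ccccc1 | intermediate
18 | (1R)-5,7,8-trimethoxy-1-methyl-1-(3-oxopentyl)-6-(propan-2-yl)-3,4-dihydronaphthalen-2(1H)-one | O=C1CCc2c(OC)c(C(C)C)c(OC)c(OC)c2[C@@]1(C)CCC(=O)CC | intermediate
19 | (4aS)-5,6,8-trimethoxy-1,4a-dimethyl-7-(propan-2-yl)-4,4a,9,10-tetrahydrophenanthren-2(3H)-one | CC1=C2CCc3c(OC)c(C(C)C)c(OC)c(OC)c3[C@@]2(C)CCC1=O | intermediate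
20 | lithium (4aS,10aR)-5,6,8-trimethoxy-1,4a-dimethyl-7-(propan-2-yl)-3,4,4a,9,10,10a-hexahydrophenanthren-2-olate | [Li]OC1=C(C)[C@@H]2CCc3c(OC)c(C(C)C)c(OC)c(OC)c3[C@@]2(C)CC1 | intermediate
21 | (4aS,10aR)-5,6,8-trimethoxy-1,1,4a-trimethyl-7-(propan-2-yl)-3,4,4a,9,10,10a-hexahydrophenanthren-2(1H)-one (trans-fused, 5α-H, 10β-methyl) | CC1(C)[C@@H]2CCc3c(OC)c(C(C)C)c(OC)c(OC)c3[C@@]2(C)CCC1=O | intermediate
22 | (5R,10S)-11,12,14-trimethoxy-4-oxa-A-homoabieta-8,11,13-trien-3-one (ring A ε-lactone) | CC1(C)[C@@H]2CCc3c(OC)c(C(C)C)c(OC)c(OC)c3[C@@]2(C)CCC(=O)O1 | intermediate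
23 | (5R,10S)-11,12,14-trimethoxy-4-oxa-A-homoabieta-8,11,13-triene-3,7-dione | CC1(C)[C@@H]2CC(=O)c3c(OC)c(C(C)C)c(OC)c(OC)c3[C@@]2(C)CCC(=O)O1 | intermediate
24 | 3-[(1S,2S)-5,7,8-trimethoxy-1-methyl-4-oxo-6-(propan-2-yl)-2-(prop-1-en-2-yl)-1,2,3,4-tetrahydronaphthalen-1-yl]propanoic acid | C=C(C)[C@@H]1CC(=O)c2c(OC)c(C(C)C)c(OC)c(OC)c2[C@@]1(C)CCC(=O)O | intermediate
25 | 3-[(1S,2S)-7-methoxy-1-methyl-4,5,8-trioxo-6-(propan-2-yl)-2-(prop-1-en-2-yl)-1,2,3,4,5,8-hexahydronaphthalen-1-yl]propanoic acid | C=C(C)[C@@H]1CC(=O)C2=C([C@@]1(C)CCC(=O)O)C(=O)C(OC)=C(C(C)C)C2=O | intermediate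
26 | 3-[(1S,2S)-5,8-dihydroxy-7-methoxy-1-methyl-4-oxo-6-(propan-2-yl)-2-(prop-1-en-2-yl)-1,2,3,4-tetrahydronaphthalen-1-yl]propanoic acid | C=C(C)[C@@H]1CC(=O)c2c(O)c(C(C)C)c(OC)c(O)c2[C@@]1(C)CCC(=O)O | target

**Totals**
Total step count: 16. Longest linear sequence: 16 steps (1 to 26).

**Steps most likely to fail and their fallbacks**

Step 9 is a risk because the peri methoxy group sits next to the reacting carbon and may slow the auxiliary-controlled Michael addition or lower its selectivity. The enantiomeric purity expected (about 90% ee) would in any case be raised by recrystallising 19 or 21. The fallback drops the covalent auxiliary. It sets out from tetralone 13 and adds it directly to ethyl vinyl ketone 16 under chiral phase-transfer catalysis, with N-[4-(trifluoromethyl)benzyl]cinchoninium bromide or its cinchonidinium pseudoenantiomer (10 mol %, toluene/50% aq. KOH, −20 °C). Whichever salt gives the (R)-adduct in a short screen is used, and the chiral ammonium enolate ion pair sets C10. The fallback comes back to the route at diketone 18 and makes no compound outside the list (entry F0).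

Step 13 is a risk because CrO3 may oxidise the electron-rich ring to a quinone or attack the isopropyl methine instead of C7. The fallback sets out from lactone 22 and replaces direct oxidation by halogenation, solvolysis and alcohol oxidation. Radical bromination (NBS, (PhCO2)2 cat., PhCF3, 80 °C) gives the 7-bromo lactone F1 as a mixture of C7 epimers. Silver-assisted hydrolysis (AgNO3, acetone/H2O, rt) gives the 7-hydroxy lactone F2. Dess–Martin periodinane (CH2Cl2, rt) oxidises F2 to the keto lactone, and the fallback comes back to the route at 23.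

Step 15 is a risk because the acyl-substituted, fully substituted ring may react sluggishly with (NH4)2Ce(NO3)6, some ortho-quinone may form, or the isopropenyl group may be attacked. The fallback sets out from 24 and fixes the regiochemistry through a phenol. Chelation-controlled cleavage of the one methoxy group peri to the C7 ketone with MgI2·OEt2 (toluene/Et2O, 60 °C) gives the 14-hydroxy-11,12-dimethoxy seco acid F3. Its p-methoxyphenol unit is then oxidised with PhI(OAc)2 (MeCN/H2O, 0 °C), which can only give the para-quinone, and the fallback comes back to the route at 25.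

**Further compounds**
F0 | step 9 | none | none
F1 | step 13 | (5R,10S)-7-bromo-11,12,14-trimethoxy-4-oxa-A-homoabieta-8,11,13-trien-3-one (C7 epimer mixture) | CC1(C)[C@@H]2CC(Br)c3c(OC)c(C(C)C)c(OC)c(OC)c3[C@@]2(C)CCC(=O)O1
F2 | step 13 | (5R,10S)-7-hydroxy-11,12,14-trimethoxy-4-oxa-A-homoabieta-8,11,13-trien-3-one (C7 epimer mixture) | CC1(C)[C@@H]2CC(O)c3c(OC)c(C(C)C)c(OC)c(OC)c3[C@@]2(C)CCC(=O)O1
F3 | step 15 | 3-[(1S,2S)-5-hydroxy-7,8-dimethoxy-1-methyl-4-oxo-6-(propan-2-yl)-2-(prop-1-en-2-yl)-1,2,3,4-tetrahydronaphthalen-1-yl]propanoic acid | C=C(C)[C@@H]1CC(=O)c2c(O)c(C(C)C)c(OC)c(OC)c2[C@@]1(C)CCC(=O)O
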